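## Retrosynthetic overview

1. Target 11 ⇒ lactone 10 (ring-opening with methanol) ⇒ chromanone 6 + (E)-hex-2-enal 7: enantioselective conjugate arylation at C8, ring closure on 7-OH (lactol 9, oxidised in the same pot).
2. 6 ⇒ open-chain tigloyl triphenol 5: quinine-catalysed intramolecular oxa-Michael addition that sets C2 and C3 (cis) and selects the phenol remote from the prenyl group.
3. 5 ⇒ tigloylphloroglucinol 3 + prenyl bromide 4; 3 ⇒ phloroglucinol 1 + tigloyl chloride 2.
4. Ring order: benzene ring bought; chromanone ring (step 3); transient pyranone ring (step 4), opened to the methyl ester.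

Assumption: (−)-quinine induces the same sense here as with simpler o-tigloylphenols (C2 = R, cis product); should it prove opposite, quinidine takes its place.

## Route

Step 1
Reactants: 1 phloroglucinol (benzene-1,3,5-triol); 2 tigloyl chloride ((E)-2-methylbut-2-enoyl chloride)
Product: 3 (E)-2-methyl-1-(2,4,6-trihydroxyphenyl)but-2-en-1-one
Conditions: 2 (1.05 equiv), AlCl3 (3.5 equiv), PhNO2/CH2Cl2, 0 °C → rt, 3 h; ice/1 M HCl
Reagents that add atoms: tigloyl chloride 2, C/C=C(\C)C(Cl)=O
Why: Friedel–Crafts acylation: the C3-symmetric triphenol gives one regioisomer, the ketone–aluminium chelate stops a second acylation, and at or below room temperature the E-enone is released uncyclised on cold acidic work-up.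

Step 2
Reactants: 3 (E)-2-methyl-1-(2,4,6-trihydroxyphenyl)but-2-en-1-one; 4 prenyl bromide (1-bromo-3-methylbut-2-ene)
Product: 5 (E)-2-methyl-1-[2,4,6-trihydroxy-3-(3-methylbut-2-en-1-yl)phenyl]but-2-en-1-one
Conditions: 4 (1.0 equiv), 5% aq KOH (3.2 equiv), Ar, 0 °C, 1 h; poured into ice-cold 2 M HCl
Reagents that add atoms: prenyl bromide 4, CC(C)=CCBr
Why: C-alkylation of the ambident polyphenoxide (SN2; water favours C over O); the two free ring carbons of 3 are equivalent, so a single C-prenyl isomer results, and in excess hydroxide the enone is a deactivated vinylogous carboxylate that stays ring-open (as 2′-hydroxychalcones do in alkali) until the fast cold acid quench.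

Step 3
Reactants: 5 (E)-2-methyl-1-[2,4,6-trihydroxy-3-(3-methylbut-2-en-1-yl)phenyl]but-2-en-1-one
Product: 6 (2R,3S)-5,7-dihydroxy-2,3-dimethyl-6-(3-methylbut-2-en-1-yl)-2,3-dihydro-4H-chromen-4-one (cis)
Conditions: (−)-quinine (20 mol%), PhCl, 10 °C, 48–72 h; chromatography removes the minor 8-prenyl isomer
Reagents that add atoms: none
Why: Proposed new method: asymmetric intramolecular oxa-Michael addition on an unprotected triphenol (closest known type: quinine-catalysed cyclisation of o-tigloylphenols to cis-2,3-dimethylchroman-4-ones); the quinuclidine nitrogen acts as general base on the less hindered, more acidic 6-OH (flanked by H) while the 2-OH, buttressed by the prenyl group, stays locked in the hydrogen bond to the carbonyl (prenylated 2′,4′,6′-trihydroxychalcones likewise close mainly to 6-prenylflavanones), the chiral ion pair adds to one enone face to set C2 as R, and kinetic protonation of the enol sets C3 as S (cis).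

Step 4
Reactants: 6 (2R,3S)-5,7-dihydroxy-2,3-dimethyl-6-(3-methylbut-2-en-1-yl)-2,3-dihydro-4H-chromen-4-one; 7 (E)-hex-2-enal; 8 methanol
Product: 11 methyl (3S)-3-[(2R,3S)-5,7-dihydroxy-2,3-dimethyl-6-(3-methylbut-2-en-1-yl)-4-oxo-3,4-dihydro-2H-chromen-8-yl]hexanoate, via lactol 9 (not isolated), via lactone 10 (not isolated)
Conditions: 7 (1.3 equiv), (R)-2-[diphenyl(trimethylsilyloxy)methyl]pyrrolidine (20 mol%), PhCO2H (20 mol%), toluene, 0 °C, 24 h; volatiles removed; then MeOH/THF 1:1, 1,4-dimethyl-1,2,4-triazolium iodide (10 mol%), DBU (0.4 equiv), 3,3′,5,5′-tetra-tert-butyldiphenoquinone (1.2 equiv), rt, 6 h; AcOH quench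
Reagents that add atoms: (E)-hex-2-enal 7, CCC/C=C/C=O; methanol 8, CO
Why: Iminium-ion Friedel–Crafts alkylation/hemiacetalisation followed by NHC-catalysed oxidative esterification: C8 is the only free ring carbon and 7-OH the only adjacent phenol, the (R)-amine shields one face of the (E)-iminium so the arene adds to the opposite face of the β-carbon and gives 3S, and the acyl azolium derived from 9 lactonises to 10, which the buffered methanolic medium opens to 11 without touching C2/C3.

## Compound list

1 | phloroglucinol (benzene-1,3,5-triol) | Oc1cc(O)cc(O)c1 | starting material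
2 | tigloyl chloride, (E)-2-methylbut-2-enoyl chloride | C/C=C(\C)C(Cl)=O | starting material
3 | (E)-2-methyl-1-(2,4,6-trihydroxyphenyl)but-2-en-1-one | C/C=C(\C)C(=O)c1c(O)cc(O)cc1O | intermediate
4 | prenyl bromide, 1-bromo-3-methylbut-2-ene | CC(C)=CCBr | starting material
5 | (E)-2-methyl-1-[2,4,6-trihydroxy-3-(3-methylbut-2-en-1-yl)phenyl]but-2-en-1-one | C/C=C(\C)C(=O)c1c(O)cc(O)c(CC=C(C)C)c1O | intermediate
6 | (2R,3S)-5,7-dihydroxy-2,3-dimethyl-6-(3-methylbut-2-en-1-yl)-2,3-dihydro-4H-chromen-4-one | Oc1cc2O[C@H](C)[C@H](C)C(=O)c2c(O)c1CC=C(C)C | intermediate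
7 | (E)-hex-2-enal | CCC/C=C/C=O | starting material
8 | methanol | CO | starting material
9 | lactol: (2R,3S,10S)-5,8-dihydroxy-2,3-dimethyl-6-(3-methylbut-2-en-1-yl)-10-propyl-2,3,9,10-tetrahydro-4H,8H-pyrano[2,3-f]chromen-4-one (both C8 anomers) | CCC[C@H]1CC(O)Oc2c1c1O[C@H](C)[C@H](C)C(=O)c1c(O)c2CC=C(C)C | intermediate
10 | lactone: (2R,3S,10S)-5-hydroxy-2,3-dimethyl-6-(3-methylbut-2-en-1-yl)-10-propyl-2,3,9,10-tetrahydropyrano[2,3-f]chromene-4,8-dione | CCC[C@H]1CC(=O)Oc2c1c1O[C@H](C)[C@H](C)C(=O)c1c(O)c2CC=C(C)C | intermediate
11 | methyl (3S)-3-[(2R,3S)-5,7-dihydroxy-2,3-dimethyl-6-(3-methylbut-2-en-1-yl)-4-oxo-3,4-dihydro-2H-chromen-8-yl]hexanoate | CCC[C@@H](CC(=O)OC)c1c(O)c(CC=C(C)C)c(O)c2c1O[C@H](C)[C@H](C)C2=O | target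

## Step count and risks

Total step count: 4. Longest linear sequence: 4.

Steps most likely to fail:

**Step 3** (regioselection between the two ortho-phenols, enantioselectivity on a free triphenol, racemic background cyclisation). Fallback, setting out from 3 and coming back at 6: the cyclisation is run before prenylation, where both ortho-phenols are equivalent. 3 with (−)-quinine (20 mol%) in PhCl at 10 °C gives (2R,3S)-5,7-dihydroxy-2,3-dimethyl-2,3-dihydro-4H-chromen-4-one F3. Its mono-sodium 7-phenoxide (NaH, 1.0 equiv, toluene, 0 °C; no excess base, so the cis stereocentres are not exposed to anything stronger than a phenoxide) is then C-alkylated with 4, mainly at C6, the carbon between the two oxygens. The C8 isomer and the O-ether are separated, giving 6.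

**Step 2** (the enone may cyclise under base; over-alkylation and O-alkylation). Fallback, setting out from 3 and coming back at 5: the prenyl group is delivered through oxygen under neutral conditions. 2-Methylbut-3-en-2-ol and methyl chloroformate (pyridine, CH2Cl2, 0 °C) give 2-methylbut-3-en-2-yl methyl carbonate F1. With the zerovalent palladium complex Pd(PPh3)4 (2 mol%) in THF at 0 °C, F1 etherifies the most acidic, unchelated 4-OH of 3 at the tertiary terminus to give (E)-1-{2,6-dihydroxy-4-[(2-methylbut-3-en-2-yl)oxy]phenyl}-2-methylbut-2-en-1-one F2. Warming F2 in toluene (80 °C) triggers the aromatic Claisen rearrangement onto either of the two equivalent ortho carbons and gives 5.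

**Step 4** (nucleophilicity of C8 toward the iminium ion, compatibility of the two organocatalysts, epimerisation of the cis-chromanone by base). Fallback, setting out from 6 and coming back at 10, then 11: the hexenoyl unit is brought in at the acid oxidation level. 6 and 7 are treated with a chiral aminoindanol-derived N-mesityl triazolium chloride (10 mol%, enantiomer chosen in a model run), 3,3′,5,5′-tetra-tert-butyldiphenoquinone and LiOAc in THF at rt. This forms the α,β-unsaturated acyl azolium, which annulates across C8/7-OH (Coates–Claisen-type [3+3] reaction) to give lactone 10 directly. 10 is isolated and opened with MeOH (cat. camphorsulfonic acid, rt) to 11.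

## Further compounds

F1 | step 2 | 2-methylbut-3-en-2-yl methyl carbonate | COC(=O)OC(C)(C)C=C
F2 | step 2 | (E)-1-{2,6-dihydroxy-4-[(2-methylbut-3-en-2-yl)oxy]phenyl}-2-methylbut-2-en-1-one | C/C=C(\C)C(=O)c1c(O)cc(OC(C)(C)C=C)cc1O
F3 | step 3 | (2R,3S)-5,7-dihydroxy-2,3-dimethyl-2,3-dihydro-4H-chromen-4-one | Oc1cc2O[C@H](C)[C@H](C)C(=O)c2c(O)c1
F0 | step 4 | none | none
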